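The midnight flask held 0.0500 M of substrate and 0.00150 M of free catalyst, yet its target had crept to 0.01883 M by 77 min, 0.0312 M short of the substrate charged.

| flask | substrate | free catalyst | target | time |
|---|---|---|---|---|
| midnight | 0.0500 M | 0.00150 M |  |  |
| dusk | 0.0300 M | 0.00150 M |  |  |
| spring | 0.0500 M | 0.00450 M |  |  |
| summer | 0.0250 M | 0.00150 M |  |  |
| dawn | 0.0500 M | 0.00150 M | 0.0150 M | 77 min |

| run | time / min | [target] / M |
|---|---|---|
| midnight run | 11 | 0.00819 |
| midnight run | 22 | 0.01292 |
| midnight run | 33 | 0.01597 |
| midnight run | 44 | 0.01686 |
| midnight run | 55 | 0.01803 |
| midnight run | 66 | 0.01838 |
| midnight run | 77 | 0.01883 |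
| dusk run | 11 | 0.00887 |
| dusk run | 22 | 0.01426 |
| dusk run | 33 | 0.01721 |
| dusk run | 44 | 0.01944 |
| dusk run | 55 | 0.02104 |
| dusk run | 66 | 0.02238 |
| dusk run | 77 | 0.02339 |
| spring run | 11 | 0.04953 |
| spring run | 22 | 0.04990 |
| spring run | 33 | 0.05008 |
| spring run | 44 | 0.04997 |
| spring run | 55 | 0.05022 |
| spring run | 66 | 0.05002 |
| spring run | 77 | 0.05021 |
| summer run | 11 | 0.00840 |
| summer run | 22 | 0.01324 |
| summer run | 33 | 0.01636 |
| summer run | 44 | 0.01871 |
| summer run | 55 | 0.02035 |
| summer run | 66 | 0.02135 |
| summer run | 77 | 0.02255 |

(scatter of a reading: 2 × 10⁻⁴ M)

- Overall: substrate -> target, with free catalyst as catalyst.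
- Constant volume, constant temperature.
- Readings of a species count what is bound in complexes too.
- An order is taken over about fifteen percent of the charge, up and down.
- A share of target counts the target that was charged too.

- the power of [substrate] that the first rate follows, about the charge of the midnight run; measure it at two percent of substrate made into target (one fixed amount of target, the same in the runs compared)
- the power of [free catalyst] that the first rate follows, about the charge of the midnight run; measure it at two percent of substrate made into target
- target in the dawn run at 77 min, as a share of the substrate charged

I took the settings in turn. A rate proportional to substrate would have fallen with the charge, but summer, with half the substrate of midnight, read 0.00840 M at 11 min against 0.00819 M, and dusk read 0.00887 M. So I put the order in substrate near zero, slightly below it. Less substrate still ended higher: summer reached 0.02255 M at 77 min, above midnight.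

A rate proportional to catalyst would have gained a factor 3.00 in spring. Instead spring read 0.04953 M at 11 min from a charge of 0.0500 M, which is 6.05 times midnight's reading and is capped by that charge. Read as an order, that ratio of capped readings gives 1.64, a rough estimate, and I committed to 2.

Charged target would matter if target choked the flask, but dusk rose from 0.02104 M at 55 min to 0.02339 M at 77 min, past midnight's last reading. So I let dawn's 0.0150 M of charged target stand idle, which makes dawn a midnight flask with an onlooker.

Midnight's second interval gained a fraction q = 0.578 of its first. I defined the reach as the target a flask can make if every equal interval yields q of the one before, which is the first gain divided by 1 − q. For midnight it is 0.0194 M. By 77 min dawn should have made 0.0190 M, so with its charged target I expected 67.9%.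

The forecast gave −0.2, 2 and 50%, saying of dawn: “I can't separate these cleanly, so I hedge between them.” My dawn figure stood higher.

The flask gives −0.17, 2.1 and 67.8%.

    free catalyst + substrate ⇌ catalyst-substrate complex, settled at all times (27.00 /M)
    catalyst-substrate complex + free catalyst → target + 2 free catalyst (1794 /M/min)
    catalyst-substrate complex → spent catalyst + substrate (0.05016 /min)

Dawn made 0.0189 M of target, against my 0.0190 M, and that lies inside the reach of 0.0194 M. Dawn's share is held down by catalyst-substrate complex turning into spent catalyst, which is catalyst deactivation. The same dawn flask without that step reaches 129%, so it makes 0.0495 M of target, 2.55 times the reach and 61 percentage points above the share as it is.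

The readings are calculated on assumed constants.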